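(The runs stem from a simulated flask for substances that don't exist; the scatter is artificial.)

Time is the question here: the flask is asked for at 8.0 min, while the grey run, with the same charge of coupling partner and less substrate, stops at 2.50 min.

common to all: coupling partner 0.292 M

|  | substrate | remark | time |
|---|---|---|---|
| grey | 0.036 M | run made earlier |  |
| flask | 0.073 M |  | 8.0 min |

grey run (percent of the substrate charged)

| time / min | isomer of the product / % | substrate / % |
|---|---|---|
| 0.333 | 3.4 | 94.6 |
| 0.667 | 7.9 | 90.5 |
| 1.00 | 11.1 | 86.3 |
| 1.33 | 13.1 | 82.4 |
| 1.50 | 14.0 | 81.0 |
| 2.00 | 17.2 | 77.7 |
| 2.50 | 20.1 | 74.5 |

(standard deviation of a reading: 0.5 percentage points)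

- the numbers in the tables scatter with a standard deviation of 0.5 percentage points

* amount of isomer of the product in the flask at 8.0 min, in percent of the substrate charged
* amount of substrate in the flask at 8.0 min, in percent of the substrate charged
* concentration of coupling partner at 8.0 min, in M

Over its first minute the grey run makes isomer of the product at 0.111 /min of the substrate charged, and over its last minute at 0.0610 /min, a slowing by a factor 0.550. Substrate between these windows falls by a factor 0.835, which leaves a factor 0.658. If the rate follows substrate and coupling partner, this rest is lost partner. Yet the substrate consumed, taken one to one, equals 3.14% of the partner charge, less than the 34.2% slowing. This reckoning therefore lets the partner consume itself in pairs, so the rate falls as one over one plus t/τ. Here τ, the self-loss time of the coupling partner, is the time in which it would fall to half, read from the two windows as 2.39 min, and it shortens as the partner charge grows. The slowing accumulates: 8.0 min count as τ times the logarithm of one plus t/τ, or 3.51 min at the starting rate of 0.144 /min. With 78.8% of lost substrate going to isomer, this reckoning expects 52.6% substrate, 37.4% isomer and 0.0326 M coupling partner.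

The forecast, holding that “something is shutting the reaction down”, gives 62% substrate, 30% isomer of the product and 0.264 M coupling partner, so it parts from this reckoning on the partner.

The flask holds 31.7% isomer of the product. It also holds 56.2% substrate and 0.0443 M coupling partner, the forecast's partner being 5.96 times this.

    substrate + coupling partner → isomer of the product (k = 0.00841 /M/s)
    substrate ⇌ tautomer (K = 0.0145, k = 7.73 × 10⁻⁴ /s)
    2 coupling partner → self-condensation product (k = 0.0162 /M/s)
    coupling partner + tautomer → target (k = 0.451 /M/s)

In the neighbour charged with 1.2 M of coupling partner, τ shortens to 0.582 min, which leaves 0.0814 M before substrate takes its share, and that flask holds 0.0549 M. The asked flask has not come to rest at 8.0 min. Ten times the time gives 8.46 min at the starting rate, 2.41 times the 3.51 min. At 80.0 min the asked flask has gained 15 points of isomer of the product. Its substrate stands at 31.5% beside 0.00212 M of coupling partner.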